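**Plan**

- Numbering: ring A C1–C6 (C1 carries =CH2, C5 the two methyls, C6 the side chain), chain C7(OH)–C8=C9(CH3), ring B C1'–C6' (C1' on C9, C4' = C(CH3)OH, C5' = CHBr).
- Enabling feature: the C7 oxygen and the C9 methyl are cis across C8=C9, so O7 and an oxygenated C9–CH2O can be held by one silicon atom in a seven-membered ring O–Si–O–CH2–C9=C8–C7.
- Cuts: C9–CH3 back to C9–CH2O; C8=C9 (ring-closing metathesis on the silicon bridge); the two Si–O bonds; in ring A, C6–C7 (allylboration of acrolein) and C3=C4 (metathesis); in ring B, the allylic C–O, C9=CH2, C4'–CH3 and C5'–Br.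
- Forward: ring A is closed at C3=C4, then C6–C7 is joined. Ring B comes from (R)-cyclohex-3-ene-1-carboxylic acid. The halves are joined through silicon, the seven-membered ring closes at C8=C9, then it is opened and excised.
- Stereochemistry: C6/C7 from a chair allylboration under a chiral phosphoric acid. Ring B from the stereocentre of the acid through bromolactonisation, diaxial epoxide opening, methyl addition anti to bromine and equilibration at C1'. The E alkene follows from the ring-cis alkene of the silacycle.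

Key step: step 17

Assumption: the chiral phosphoric acid in step 8 is taken to select the aldehyde face as it does with allyl and (E)-crotyl pinacol boronates, which calls for the (S)-acid; were the sense reversed on this substrate, the (R)-acid would be used.

**Route**

Step 1
Reactants: 1 2,2-dimethylbut-3-enoic acid
Product: 2 2,2-dimethylbut-3-en-1-ol
Conditions: LiAlH4, Et2O, 0 °C → rt
Reagents that add atoms: none
Why: Hydride reduction of the carboxylic acid to the primary alcohol; the isolated vinyl group is inert to LiAlH4.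

Step 2
Reactants: 2 2,2-dimethylbut-3-en-1-ol
Product: 3 2,2-dimethylbut-3-enal
Conditions: TEMPO (10 mol %), PhI(OAc)2, CH2Cl2, rt; carried on as a solution
Reagents that add atoms: none
Why: Oxoammonium (TEMPO) oxidation stops at the aldehyde, which has no α-hydrogen and so can neither enolise nor move its alkene into conjugation.

Step 3
Reactants: 4 triethyl phosphonoacetate; 5 allyl bromide
Product: 6 ethyl 2-(diethoxyphosphoryl)pent-4-enoate (racemic)
Conditions: NaH, THF, 0 °C → rt
Reagents that add atoms: none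
Why: C-alkylation of the stabilised phosphonate carbanion by SN2 displacement on allyl bromide.

Step 4
Reactants: 3 2,2-dimethylbut-3-enal; 6 ethyl 2-(diethoxyphosphoryl)pent-4-enoate
Product: 7 ethyl (2E)-4,4-dimethyl-2-(prop-2-en-1-yl)hexa-2,5-dienoate
Conditions: NaH, THF, 0 °C → rt
Reagents that add atoms: none
Why: Horner–Wadsworth–Emmons olefination, in which the bulky tertiary-alkyl group of the aldehyde should end up trans to the ester (E), the isomer whose vinyl and allyl arms are cis; any Z isomer cannot cyclise and is removed after step 5.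

Step 5
Reactants: 7 ethyl (2E)-4,4-dimethyl-2-(prop-2-en-1-yl)hexa-2,5-dienoate
Product: 8 ethyl 3,3-dimethylcyclohexa-1,4-diene-1-carboxylate
Conditions: second-generation Grubbs catalyst RuCl2(H2IMes)(PCy3)(=CHPh) (3 mol %), CH2Cl2, 40 °C
Reagents that add atoms: none
Why: Ring-closing metathesis of the cis-disposed allyl and vinyl arms closes the six-membered ring at C3=C4 with loss of ethene, while the conjugated trisubstituted alkene does not take part.

Step 6
Reactants: 8 ethyl 3,3-dimethylcyclohexa-1,4-diene-1-carboxylate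
Product: 9 (3,3-dimethylcyclohexa-1,4-dien-1-yl)methanol
Conditions: iBu2AlH (2.2 equiv), CH2Cl2, −78 °C; aq. potassium sodium tartrate
Reagents that add atoms: none
Why: 1,2-Reduction of the conjugated ester by the aluminium hydride gives the primary allylic alcohol without touching either alkene.

Step 7
Reactants: 9 (3,3-dimethylcyclohexa-1,4-dien-1-yl)methanol
Product: 10 2-[(3,3-dimethylcyclohexa-1,4-dien-1-yl)methyl]-4,4,5,5-tetramethyl-1,3,2-dioxaborolane
Conditions: B2pin2, [Pd(MeCN)4](BF4)2 (5 mol %), DMSO–MeOH, rt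
Reagents that add atoms: bis(pinacolato)diboron, CC1(C)OB(OC1(C)C)B1OC(C)(C)C(C)(C)O1
Why: Palladium-catalysed borylation of the allylic alcohol through a π-allyl intermediate, which the diboron traps at the unhindered CH2 terminus to give the primary allyl boronate.

Step 8
Reactants: 10 2-[(3,3-dimethylcyclohexa-1,4-dien-1-yl)methyl]-4,4,5,5-tetramethyl-1,3,2-dioxaborolane; 11 acrolein
Product: 12 (1R)-1-[(1R)-2,2-dimethyl-6-methylidenecyclohex-3-en-1-yl]prop-2-en-1-ol
Conditions: (S)-TRIP [(S)-3,3'-bis(2,4,6-triisopropylphenyl)-1,1'-binaphthyl-2,2'-diyl hydrogen phosphate] (5 mol %), 4 Å MS, toluene, −30 °C; aqueous work-up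
Reagents that add atoms: none
Why: Chiral phosphoric acid-catalysed allylboration through a closed chair (Zimmerman–Traxler) transition state, in which the ring makes C5 the E substituent of the allyl unit and so gives the anti C6/C7 relationship, the catalyst selects the aldehyde face, and the allyl transposition creates the exocyclic methylene.

Step 9
Reactants: 13 (1R)-cyclohex-3-ene-1-carboxylic acid
Product: 14 (1R,4R,5R)-4-bromo-6-oxabicyclo[3.2.1]octan-7-one
Conditions: NBS, CaO (cat.), CH2Cl2, 0 °C → rt
Reagents that add atoms: N-bromosuccinimide, O=C1CCC(=O)N1Br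
Why: Bromolactonisation, in which the carboxyl group opens the bromonium ion at C3 to give the bridged γ-lactone, so the stereocentre of 13 fixes oxygen cis and bromine trans to the carboxyl carbon.

Step 10
Reactants: 14 (1R,4R,5R)-4-bromo-6-oxabicyclo[3.2.1]octan-7-one
Product: 16 (1R,3R,6S)-N-methoxy-N-methyl-7-oxabicyclo[4.1.0]heptane-3-carboxamide, via bromohydrin amide 15 (not isolated)
Conditions: MeNH(OMe)·HCl, AlMe3, CH2Cl2, 0 °C → rt; aq. potassium sodium tartrate; then K2CO3, MeOH, 0 °C → rt
Reagents that add atoms: N,O-dimethylhydroxylamine hydrochloride, CNOC.Cl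
Why: Weinreb aminolysis of the lactone by the aluminium amide frees the C3 hydroxyl, whose alkoxide then displaces the trans C4 bromide (intramolecular SN2) to give the oxirane cis to the amide as one diastereomer.

Step 11
Reactants: 16 (1R,3R,6S)-N-methoxy-N-methyl-7-oxabicyclo[4.1.0]heptane-3-carboxamide
Product: 17 (1R,3S,4S)-3-bromo-4-hydroxy-N-methoxy-N-methylcyclohexane-1-carboxamide
Conditions: 48% aq. HBr, THF, 0 °C
Reagents that add atoms: hydrogen bromide, Br
Why: Acid-mediated epoxide opening by bromide in the trans-diaxial (Fürst–Plattner) mode: with the amide equatorial only attack at C3 from the face opposite the oxirane leads to a chair, so bromine enters at C3 trans to the amide and the hydroxyl stays on C4.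

Step 12
Reactants: 17 (1R,3S,4S)-3-bromo-4-hydroxy-N-methoxy-N-methylcyclohexane-1-carboxamide
Product: 18 (1R,3S)-3-bromo-N-methoxy-N-methyl-4-oxocyclohexane-1-carboxamide
Conditions: Dess–Martin periodinane, CH2Cl2, 0 °C → rt; used without delay
Reagents that add atoms: none
Why: Hypervalent-iodine oxidation of the secondary alcohol under near-neutral conditions gives the α-bromo ketone with its axial bromine intact.

Step 13
Reactants: 18 (1R,3S)-3-bromo-N-methoxy-N-methyl-4-oxocyclohexane-1-carboxamide
Product: 20 1-[(1S,3S,4R)-3-bromo-4-hydroxy-4-methylcyclohexyl]ethan-1-one, via trans ketone 19 (not isolated)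
Conditions: MeMgBr (3.5 equiv), THF, −78 → 0 °C; aq. NH4Cl; then K2CO3 (cat.), MeOH, rt
Reagents that add atoms: methylmagnesium bromide, C[Mg]Br
Why: Grignard addition anti to the axial C–Br bond (Cornforth/polar Felkin–Anh control) sets the tertiary carbinol cis to bromine, the Weinreb amide gives the methyl ketone in the same flask, and carbonate-mediated enolisation then equilibrates C1 towards the isomer in which acetyl, bromine and methyl are all equatorial, the minor epimer being recycled.

Step 14
Reactants: 20 1-[(1S,3S,4R)-3-bromo-4-hydroxy-4-methylcyclohexyl]ethan-1-one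
Product: 21 (1R,2S,4S)-2-bromo-1-methyl-4-(prop-1-en-2-yl)cyclohexan-1-ol
Conditions: Ph3PCH3Br, KOtBu (2.5 equiv each), THF, 0 °C → rt
Reagents that add atoms: methyltriphenylphosphonium bromide, C[P+](c1ccccc1)(c1ccccc1)c1ccccc1.[Br-]
Why: Wittig methylenation of the methyl ketone, with excess ylide covering the free tertiary hydroxyl, whose cis alkoxide cannot displace the neighbouring bromide.

Step 15
Reactants: 21 (1R,2S,4S)-2-bromo-1-methyl-4-(prop-1-en-2-yl)cyclohexan-1-ol
Product: 22 (1R,2S,4S)-2-bromo-4-(3-hydroxyprop-1-en-2-yl)-1-methylcyclohexan-1-ol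
Conditions: SeO2 (0.5 equiv), tBuOOH, CH2Cl2, rt
Reagents that add atoms: selenium dioxide, O=[Se]=O; tert-butyl hydroperoxide, CC(C)(C)OO
Why: Selenium dioxide allylic oxidation (ene reaction then [2,3]-sigmatropic shift) of the 1,1-disubstituted alkene, which by the usual preference for CH3 over a ring CH should oxidise the allylic methyl group to the 2-substituted prop-2-en-1-ol.

Step 16
Reactants: 12 (1R)-1-[(1R)-2,2-dimethyl-6-methylidenecyclohex-3-en-1-yl]prop-2-en-1-ol; 23 dichlorodi(propan-2-yl)silane; 22 (1R,2S,4S)-2-bromo-4-(3-hydroxyprop-1-en-2-yl)-1-methylcyclohexan-1-ol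
Product: 25 (1R,2S,4S)-2-bromo-4-{3-[({(1R)-1-[(1R)-2,2-dimethyl-6-methylidenecyclohex-3-en-1-yl]prop-2-en-1-yl}oxy)di(propan-2-yl)silyloxy]prop-1-en-2-yl}-1-methylcyclohexan-1-ol (acyclic silaketal), via chlorosilane 24 (not isolated)
Conditions: 12, 23 (3 equiv), imidazole, CH2Cl2, 0 °C → rt; excess 23 removed in vacuo; then 22, imidazole, DMF, rt
Reagents that add atoms: none
Why: Stepwise silyl ether formation (substitution at silicon), in which the hindered secondary alcohol takes one chloride of the excess dichlorosilane and the monochlorosilane is then captured by the primary allylic hydroxyl of 22 in preference to its tertiary hydroxyl.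

Step 17
Reactants: 25 acyclic silaketal
Product: 26 (1R,2S,4S)-2-bromo-4-{(4R)-4-[(1R)-2,2-dimethyl-6-methylidenecyclohex-3-en-1-yl]-2,2-di(propan-2-yl)-4,7-dihydro-1,3,2-dioxasilepin-6-yl}-1-methylcyclohexan-1-ol (cyclic silaketal)
Conditions: second-generation Grubbs catalyst RuCl2(H2IMes)(PCy3)(=CHPh) (10 mol %), 1,4-benzoquinone (10 mol %), toluene (0.005 M), 80 °C, argon sparge
Reagents that add atoms: none
Why: Ring-closing olefin metathesis on a temporary silicon tether: the ruthenium carbene exchanges onto the only monosubstituted alkene (the C8 vinyl group), adds intramolecularly across the 1,1-disubstituted C9 methylene through a ruthenacyclobutane and releases ethene. The closest known reaction type is the closure of bis(allyloxy)dialkylsilanes to 4,7-dihydro-1,3,2-dioxasilepines carrying a trisubstituted ring alkene. The one new ring is the seven-membered dioxasilepine, closed by joining C8 to C9 across the O–Si–O bridge. No stereocentre is created; the alkene can only be ring-cis, which puts C7 and the oxygenated CH2 on the same side and so encodes the E geometry of the final alkene once CH2O becomes CH3. The step needs chemoselectivity against ring A: the exocyclic methylene could only close a cyclobutene and the C3=C4 alkene sits in an unstrained cyclohexene next to the quaternary carbon, so neither should compete with the tethered closure, and high dilution suppresses dimerisation through the vinyl group.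

Step 18
Reactants: 26 cyclic silaketal
Product: 27 (1R,2S,4S)-2-bromo-4-[(2Z,4R)-4-[(1R)-2,2-dimethyl-6-methylidenecyclohex-3-en-1-yl]-1-hydroxy-4-{[methyldi(propan-2-yl)silyl]oxy}but-2-en-2-yl]-1-methylcyclohexan-1-ol
Conditions: MeLi (2.5 equiv), THF, −78 → −30 °C; H2O at −30 °C
Reagents that add atoms: methyllithium, [Li]C
Why: Ring opening of the cyclic dialkoxysilane by substitution at silicon with an alkyllithium, in which, by analogy with alkyllithium openings of silylene acetals, the Si–O bond to the less hindered primary oxygen should break, leaving O7 silylated and the primary allylic hydroxyl free (one equivalent is consumed by the tertiary hydroxyl, and the cold quench forestalls silyl migration).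

Step 19
Reactants: 27 mono-silyl ether diol
Product: 29 (1R,2S,4S)-2-bromo-4-[(2E,4R)-4-[(1R)-2,2-dimethyl-6-methylidenecyclohex-3-en-1-yl]-4-{[methyldi(propan-2-yl)silyl]oxy}but-2-en-2-yl]-1-methylcyclohexan-1-ol, via allylic mesylate 28 (not isolated)
Conditions: MsCl, Et3N, THF, −40 °C; then LiBHEt3 (4 equiv), −78 → 0 °C
Reagents that add atoms: none
Why: Selective mesylation of the primary allylic hydroxyl followed by SN2 displacement with the hydride of LiBHEt3 turns CH2OH into the C9 methyl group; the silylated O7 cannot close a 2,5-dihydrofuran and the hindered secondary bromide should be left alone at 0 °C or below.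

Step 20
Reactants: 29 silyl ether of the target
Product: 30 (1R,2S,4S)-2-bromo-4-[(2E,4R)-4-[(1R)-2,2-dimethyl-6-methylidenecyclohex-3-en-1-yl]-4-hydroxybut-2-en-2-yl]-1-methylcyclohexan-1-ol (target, CNP0362245.1)
Conditions: Bu4NF, THF, 0 °C → rt
Reagents that add atoms: none
Why: Fluoride-mediated cleavage of the silyl ether (Si–F bond formation) frees the C7 hydroxyl without harming the cis-bromohydrin, which cannot close to an epoxide.

**Compound list**

1 | 2,2-dimethylbut-3-enoic acid | C=CC(C)(C)C(=O)O | starting material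
2 | 2,2-dimethylbut-3-en-1-ol | C=CC(C)(C)CO | intermediate
3 | 2,2-dimethylbut-3-enal | C=CC(C)(C)C=O | intermediate
4 | triethyl phosphonoacetate | CCOC(=O)CP(=O)(OCC)OCC | starting material
5 | allyl bromide (3-bromoprop-1-ene) | C=CCBr | starting material
6 | ethyl 2-(diethoxyphosphoryl)pent-4-enoate (racemic) | CCOC(=O)C(CC=C)P(=O)(OCC)OCC | intermediate
7 | ethyl (2E)-4,4-dimethyl-2-(prop-2-en-1-yl)hexa-2,5-dienoate | CCOC(=O)/C(CC=C)=C/C(C)(C)C=C | intermediate
8 | ethyl 3,3-dimethylcyclohexa-1,4-diene-1-carboxylate | CCOC(=O)C1=CC(C)(C)C=CC1 | intermediate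
9 | (3,3-dimethylcyclohexa-1,4-dien-1-yl)methanol | OCC1=CC(C)(C)C=CC1 | intermediate
10 | 2-[(3,3-dimethylcyclohexa-1,4-dien-1-yl)methyl]-4,4,5,5-tetramethyl-1,3,2-dioxaborolane | CC1(C)C=CCC(CB2OC(C)(C)C(C)(C)O2)=C1 | intermediate
11 | acrolein (prop-2-enal) | C=CC=O | starting material
12 | (1R)-1-[(1R)-2,2-dimethyl-6-methylidenecyclohex-3-en-1-yl]prop-2-en-1-ol (ring A alcohol) | C=C1CC=CC(C)(C)[C@@H]1[C@H](O)C=C | intermediate
13 | (1R)-cyclohex-3-ene-1-carboxylic acid | OC(=O)[C@H]1CC=CCC1 | starting material
14 | (1R,4R,5R)-4-bromo-6-oxabicyclo[3.2.1]octan-7-one | O=C1O[C@@H]2C[C@H]1CC[C@H]2Br | intermediate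
15 | (1R,3R,4R)-4-bromo-3-hydroxy-N-methoxy-N-methylcyclohexane-1-carboxamide | CON(C)C(=O)[C@@H]1CC[C@@H](Br)[C@H](O)C1 | intermediate (not isolated)
16 | (1R,3R,6S)-N-methoxy-N-methyl-7-oxabicyclo[4.1.0]heptane-3-carboxamide | CON(C)C(=O)[C@@H]1CC[C@@H]2O[C@@H]2C1 | intermediate
17 | (1R,3S,4S)-3-bromo-4-hydroxy-N-methoxy-N-methylcyclohexane-1-carboxamide | CON(C)C(=O)[C@@H]1CC[C@H](O)[C@@H](Br)C1 | intermediate
18 | (1R,3S)-3-bromo-N-methoxy-N-methyl-4-oxocyclohexane-1-carboxamide | CON(C)C(=O)[C@@H]1CCC(=O)[C@@H](Br)C1 | intermediate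
19 | 1-[(1R,3S,4R)-3-bromo-4-hydroxy-4-methylcyclohexyl]ethan-1-one (acetyl trans to Br and OH) | CC(=O)[C@@H]1CC[C@@](C)(O)[C@@H](Br)C1 | intermediate (not isolated)
20 | 1-[(1S,3S,4R)-3-bromo-4-hydroxy-4-methylcyclohexyl]ethan-1-one (acetyl, Br and OH all cis) | CC(=O)[C@H]1CC[C@@](C)(O)[C@@H](Br)C1 | intermediate
21 | (1R,2S,4S)-2-bromo-1-methyl-4-(prop-1-en-2-yl)cyclohexan-1-ol | C=C(C)[C@H]1CC[C@@](C)(O)[C@@H](Br)C1 | intermediate
22 | (1R,2S,4S)-2-bromo-4-(3-hydroxyprop-1-en-2-yl)-1-methylcyclohexan-1-ol (ring B alcohol) | C=C(CO)[C@H]1CC[C@@](C)(O)[C@@H](Br)C1 | intermediate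
23 | dichlorodi(propan-2-yl)silane | CC(C)[Si](Cl)(Cl)C(C)C | starting material
24 | chloro({(1R)-1-[(1R)-2,2-dimethyl-6-methylidenecyclohex-3-en-1-yl]prop-2-en-1-yl}oxy)di(propan-2-yl)silane | C=C1CC=CC(C)(C)[C@@H]1[C@H](O[Si](Cl)(C(C)C)C(C)C)C=C | intermediate (not isolated)
25 | acyclic silaketal: di(propan-2-yl)silylene bis-ether of 12 (through O7) and 22 (through its primary oxygen) | C=C1CC=CC(C)(C)[C@@H]1[C@H](O[Si](C(C)C)(C(C)C)OCC(=C)[C@H]2CC[C@@](C)(O)[C@@H](Br)C2)C=C | intermediate
26 | cyclic silaketal: (1R,2S,4S)-2-bromo-4-{(4R)-4-[(1R)-2,2-dimethyl-6-methylidenecyclohex-3-en-1-yl]-2,2-di(propan-2-yl)-4,7-dihydro-1,3,2-dioxasilepin-6-yl}-1-methylcyclohexan-1-ol | C=C1CC=CC(C)(C)[C@@H]1[C@H]2C=C(CO[Si](C(C)C)(C(C)C)O2)[C@H]3CC[C@@](C)(O)[C@@H](Br)C3 | intermediate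
27 | (1R,2S,4S)-2-bromo-4-[(2Z,4R)-4-[(1R)-2,2-dimethyl-6-methylidenecyclohex-3-en-1-yl]-1-hydroxy-4-{[methyldi(propan-2-yl)silyl]oxy}but-2-en-2-yl]-1-methylcyclohexan-1-ol | C=C1CC=CC(C)(C)[C@@H]1[C@H](O[Si](C)(C(C)C)C(C)C)/C=C(\CO)[C@H]1CC[C@@](C)(O)[C@@H](Br)C1 | intermediate
28 | primary methanesulfonate of 27 | C=C1CC=CC(C)(C)[C@@H]1[C@H](O[Si](C)(C(C)C)C(C)C)/C=C(\COS(C)(=O)=O)[C@H]1CC[C@@](C)(O)[C@@H](Br)C1 | intermediate (not isolated)
29 | (1R,2S,4S)-2-bromo-4-[(2E,4R)-4-[(1R)-2,2-dimethyl-6-methylidenecyclohex-3-en-1-yl]-4-{[methyldi(propan-2-yl)silyl]oxy}but-2-en-2-yl]-1-methylcyclohexan-1-ol | C=C1CC=CC(C)(C)[C@@H]1[C@H](O[Si](C)(C(C)C)C(C)C)/C=C(\C)[C@H]1CC[C@@](C)(O)[C@@H](Br)C1 | intermediate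
30 | (1R,2S,4S)-2-bromo-4-[(2E,4R)-4-[(1R)-2,2-dimethyl-6-methylidenecyclohex-3-en-1-yl]-4-hydroxybut-2-en-2-yl]-1-methylcyclohexan-1-ol | C=C1CC=CC(C)(C)[C@@H]1[C@H](O)/C=C(\C)[C@H]1CC[C@@](C)(O)[C@@H](Br)C1 | target

**Count and risks**

Total: 20 steps. Longest linear sequence: 12 steps (steps 9–20 from 13; the branch from 1 through steps 1, 2, 4–8 and 16–20 is equally long).

Most likely to fail:

1. Step 18. Methyllithium may instead break the Si–O bond to the secondary oxygen, or the silyl group may migrate to the primary alkoxide before the quench; either way O7 would not stay protected through the deoxygenation. The fallback sets out from 26. Bu4NF in THF removes the silicon bridge to give the free triol F2. TESOTf and 2,6-lutidine in CH2Cl2 convert it into the tris(triethylsilyl) ether F3. PPTS in MeOH–CH2Cl2 at −10 °C cleaves only the primary allylic silyl ether to give the primary alcohol F4. MsCl/Et3N then LiBHEt3, as in step 19, lead through the allylic mesylate F5 to the bis(triethylsilyl) ether of the target F6. Bu4NF then gives 30, where the fallback rejoins the route.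

2. Step 8. The hindered allyl boronate, whose reacting carbon sits next to the quaternary centre, may turn over slowly under the chiral acid or be discriminated poorly, so that the uncatalysed pathway erodes the enantiomeric purity.

3. Step 13. The base-mediated equilibration at C1 may stop at an unfavourable ratio, or the ketone enolate may displace the γ-bromide and close a cyclopropane. The fallback sets out from 19, isolated after the Grignard stage. Acid is used instead of base: HC(OMe)3, MeOH and TsOH (cat.) at 40 °C epimerise C1 by acid-catalysed enolisation, and only the cis isomer can be captured by the tertiary hydroxyl as the bicyclic mixed ketal 6-bromo-3-methoxy-1,3-dimethyl-2-oxabicyclo[2.2.2]octane F1, which should drain the equilibrium. Aqueous acetic acid in THF then hydrolyses the ketal to 20, where the route resumes.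

**Further compounds**

F1 | step 13 | 6-bromo-3-methoxy-1,3-dimethyl-2-oxabicyclo[2.2.2]octane (ring stereocentres as in 20, ketal carbon as a mixture) | CC2(OC)[C@H]1CC[C@@](C)(O2)[C@@H](Br)C1
F2 | step 18 | (1R,2S,4S)-2-bromo-4-[(2Z,4R)-4-[(1R)-2,2-dimethyl-6-methylidenecyclohex-3-en-1-yl]-1,4-dihydroxybut-2-en-2-yl]-1-methylcyclohexan-1-ol (triol) | C=C1CC=CC(C)(C)[C@@H]1[C@H](O)/C=C(\CO)[C@H]1CC[C@@](C)(O)[C@@H](Br)C1
F3 | step 18 | tris(triethylsilyl) ether of F2 | C=C1CC=CC(C)(C)[C@@H]1[C@H](O[Si](CC)(CC)CC)/C=C(\CO[Si](CC)(CC)CC)[C@H]1CC[C@@](C)(O[Si](CC)(CC)CC)[C@@H](Br)C1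
F4 | step 18 | bis(triethylsilyl) ether of F2 with the primary hydroxyl free | C=C1CC=CC(C)(C)[C@@H]1[C@H](O[Si](CC)(CC)CC)/C=C(\CO)[C@H]1CC[C@@](C)(O[Si](CC)(CC)CC)[C@@H](Br)C1
F5 | step 18 | primary methanesulfonate of F4 | C=C1CC=CC(C)(C)[C@@H]1[C@H](O[Si](CC)(CC)CC)/C=C(\COS(C)(=O)=O)[C@H]1CC[C@@](C)(O[Si](CC)(CC)CC)[C@@H](Br)C1
F6 | step 18 | bis(triethylsilyl) ether of 30 (at O7 and the tertiary oxygen) | C=C1CC=CC(C)(C)[C@@H]1[C@H](O[Si](CC)(CC)CC)/C=C(\C)[C@H]1CC[C@@](C)(O[Si](CC)(CC)CC)[C@@H](Br)C1
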